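**Plan**

- Retrosynthesis: the 2,2-dimethylfuran-3(2H)-one on C8 is cut at its O–CH and CH–C(aryl) bonds, back to an α'-hydroxy ketone and then to a prenyl group. Ring A of the flavone is then cut at C5–C6, C7–C8 and C4a–C5.
- Enabling feature: ring A carries oxygen on C5, C7 and C8a, carbon on C4a and C8, and hydrogen only on C6. This is the pattern left by a ketene (C5 carbonyl carbon, C8 alpha carbon) and an alkoxyalkyne (C6–H, C7–OMe) annulated onto the C2=C3 bond of a 4-pyranone (C8a, C4a).
- Forward order: ring C with phenyl ring B attached arises first by triketone cyclodehydration. Lateral prenylation and carboxylation arm the pyranone. Ring A is closed by the ketene/methoxyacetylene benzannulation. The furanone is built last from the prenyl group (dihydroxylation, oxidation, aminomethylenation–cyclisation).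
- Stereochemistry: the target is achiral, so no stereocentre has to be controlled.

Key step: step 7

Remark: the stereocentres that arise on the way (alpha carbon of the acid and its chloride, cyclobutenone C4, dienone C4a, diol carbinol) are racemic and are all destroyed; enolates, the acetylide and carboxylate salts formed by the bases are conjugate bases of numbered compounds and are not counted separately.

**Route**

Step 1
Reactants: 1 acetylacetone (pentane-2,4-dione); 2 methyl benzoate
Product: 3 1-phenylhexane-1,3,5-trione
Conditions: NaH (4 equiv), DME, reflux; then aq. HCl, 0 °C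
Reagents that add atoms: none
Why: Claisen-type terminal aroylation of a β-diketone dianion, in which excess NaH makes the methyl carbanion of 1 that attacks the non-enolisable ester, and deprotonation of the triketone formed drives the condensation.

Step 2
Reactants: 3 1-phenylhexane-1,3,5-trione
Product: 4 2-methyl-6-phenyl-4H-pyran-4-one
Conditions: conc. H2SO4, 0 °C; then ice
Reagents that add atoms: none
Why: Acid-catalysed cyclodehydration of a 1,3,5-triketone, in which the enol oxygen of one terminal carbonyl adds to the other and water is lost, is the standard closure of the 4-pyranone ring (ring C).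

Step 3
Reactants: 4 2-methyl-6-phenyl-4H-pyran-4-one; 5 prenyl bromide (1-bromo-3-methylbut-2-ene)
Product: 6 2-(4-methylpent-3-en-1-yl)-6-phenyl-4H-pyran-4-one
Conditions: LiN(iPr)2 (1.05 equiv), THF, −78 °C; then 5, −78 → −20 °C
Reagents that add atoms: none
Why: Lateral (vinylogous) metalation of the 2-methyl group gives an extended enolate that should be alkylated at the exocyclic carbon by the primary allylic bromide in an SN2 reaction, restoring the pyranone.

Step 4
Reactants: 6 2-(4-methylpent-3-en-1-yl)-6-phenyl-4H-pyran-4-one
Product: 7 5-methyl-2-(4-oxo-6-phenyl-4H-pyran-2-yl)hex-4-enoic acid (racemic)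
Conditions: LiN(iPr)2 (1.1 equiv), THF, −78 °C; CO2 (g); cold 1 M HCl to pH 3, extraction at 0 °C
Reagents that add atoms: carbon dioxide, O=C=O
Why: A second lateral metalation at the only gamma C–H position left gives the extended enolate, which should be carboxylated at carbon by CO2; the new centre is racemic and is erased in step 7.

Step 5
Reactants: 7 5-methyl-2-(4-oxo-6-phenyl-4H-pyran-2-yl)hex-4-enoic acid
Product: 8 5-methyl-2-(4-oxo-6-phenyl-4H-pyran-2-yl)hex-4-enoyl chloride (racemic, used crude)
Conditions: 1-chloro-N,N,2-trimethylprop-1-en-1-amine (1.1 equiv), CH2Cl2, 0 °C → rt; evaporate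
Reagents that add atoms: 1-chloro-N,N,2-trimethylprop-1-en-1-amine, CC(C)=C(Cl)N(C)C
Why: Acid chloride formation with an α-chloroenamine runs under neutral conditions with an inert amide as the only co-product, so no HCl reaches the prenyl alkene and no chlorinating agent able to attack the pyranone carbonyl is present.

Step 6
Reactants: 9 chloroacetaldehyde dimethyl acetal (2-chloro-1,1-dimethoxyethane)
Product: 10 methoxyacetylene (methoxyethyne, bp about 23 °C, kept as a cold toluene solution)
Conditions: NaNH2 (3 equiv), liq. NH3, −33 °C; then sat. aq. NaCl, −70 °C; distil into toluene at −78 °C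
Reagents that add atoms: none
Why: Twofold base-induced elimination (methanol, then HCl) of a chloroacetal is the standard preparation of 1-alkoxyalkynes, the alkyne being held as its sodium acetylide until the cold aqueous quench.

Step 7
Reactants: 8 5-methyl-2-(4-oxo-6-phenyl-4H-pyran-2-yl)hex-4-enoyl chloride; 10 methoxyacetylene
Product: 15 5-hydroxy-7-methoxy-8-(3-methylbut-2-en-1-yl)-2-phenyl-4H-chromen-4-one, via pyranonyl ketene 11 (not isolated), via methoxycyclobutenone 12 (not isolated), via dienylketene 13 (not isolated), via cyclohexadienone 14 (not isolated)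
Conditions: Et3N (1.3 equiv), 10 (3 equiv), toluene, sealed tube, 0 °C → rt; then 90 °C
Reagents that add atoms: none
Why: Proposed new method: Et3N removes HCl from 8 to give ketene 11, in effect a vinylketene whose vinyl unit is the pyranone C2=C3 bond; the nucleophilic CH terminus of the ynol ether attacks the ketene carbonyl carbon in a [2+2] cycloaddition to give cyclobutenone 12, which at 90 °C opens by four-electron conrotatory cleavage of the former ketene C=C bond to dienylketene 13. Ring A is then closed by a thermal six-electron disrotatory electrocyclisation of the ketene carbon onto pyranone C3 (14), and enolisation of the dienone gives the aromatic phenol; the four-membered ring is only a transient. The closest known reaction type is the Danheiser benzannulation of vinyl- and arylketenes with alkoxy- or siloxyalkynes, here carried over to a ketene borne by a 4-pyranone, whose C2=C3 bond is less aromatic than a benzene bond and should therefore enter the electrocyclisation at least as readily. The ketene carbonyl carbon becomes C5–OH, the alkyne CH becomes C6–H, the alkyne C–OMe becomes C7 and the ketene alpha carbon becomes C8 with its prenyl group, so the bonds formed are C5–C6, C7–C8 and C4a–C5; no stereocentre is created and the centre of 8 is erased in 11. The step needs head-to-tail regiochemistry in the [2+2] addition, which the polarisation of the ynol ether secures, and a dienylketene with the pyranonyl group cis to the ketenyl carbon, which follows from the outward rotation preferred by the alkyl group and from the reversibility of the ring opening. Closure has no regiochemical choice, since pyranone C3 is the only ring carbon adjacent to the ketene-bearing C2.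

Step 8
Reactants: 15 5-hydroxy-7-methoxy-8-(3-methylbut-2-en-1-yl)-2-phenyl-4H-chromen-4-one
Product: 16 5,7-dimethoxy-8-(3-methylbut-2-en-1-yl)-2-phenyl-4H-chromen-4-one
Conditions: Me2SO4, K2CO3, acetone, reflux
Reagents that add atoms: dimethyl sulfate, COS(=O)(=O)OC
Why: Williamson etherification under forcing conditions is the usual way to methylate the hydrogen-bonded 5-hydroxyl of a flavone, and nothing else in 15 is alkylated.

Step 9
Reactants: 16 5,7-dimethoxy-8-(3-methylbut-2-en-1-yl)-2-phenyl-4H-chromen-4-one
Product: 17 8-(2,3-dihydroxy-3-methylbutyl)-5,7-dimethoxy-2-phenyl-4H-chromen-4-one (racemic)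
Conditions: OsO4 (2 mol%), NMO (1.5 equiv), acetone/H2O, rt
Reagents that add atoms: N-methylmorpholine N-oxide, C[N+]1([O-])CCOCC1 (oxygen relayed through the OsO4 catalyst); water, O
Why: Upjohn dihydroxylation should take the electron-rich trisubstituted prenyl alkene far faster than the electron-poor flavone C2=C3 bond; the new carbinol centre is racemic and is removed in step 10.

Step 10
Reactants: 17 8-(2,3-dihydroxy-3-methylbutyl)-5,7-dimethoxy-2-phenyl-4H-chromen-4-one
Product: 18 8-(3-hydroxy-3-methyl-2-oxobutyl)-5,7-dimethoxy-2-phenyl-4H-chromen-4-one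
Conditions: IBX (1.5 equiv), DMSO, rt
Reagents that add atoms: none
Why: IBX oxidation of a 1,2-diol gives the α-ketol without glycol cleavage, and only the secondary alcohol can be oxidised.

Step 11
Reactants: 18 8-(3-hydroxy-3-methyl-2-oxobutyl)-5,7-dimethoxy-2-phenyl-4H-chromen-4-one
Product: 20 tachrosin, via enaminone 19 (not isolated)
Conditions: DMF-DMA (3 equiv), toluene, 100 °C; then 1 M HCl, THF, rt
Reagents that add atoms: N,N-dimethylformamide dimethyl acetal, COC(OC)N(C)C
Why: Aminomethylenation of the methylene between aryl ring and ketone gives enaminone 19, and acid then lets the tertiary hydroxyl add to the iminium carbon and expel dimethylamine, the standard construction of a 2,2-dimethylfuran-3(2H)-one from an α'-hydroxy ketone.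

**Compound list**

1 | acetylacetone (pentane-2,4-dione) | CC(=O)CC(C)=O | starting material
2 | methyl benzoate | COC(=O)c1ccccc1 | starting material
3 | 1-phenylhexane-1,3,5-trione | CC(=O)CC(=O)CC(=O)c1ccccc1 | intermediate
4 | 2-methyl-6-phenyl-4H-pyran-4-one | Cc1cc(=O)cc(-c2ccccc2)o1 | intermediate
5 | prenyl bromide (1-bromo-3-methylbut-2-ene) | CC(C)=CCBr | starting material
6 | 2-(4-methylpent-3-en-1-yl)-6-phenyl-4H-pyran-4-one | CC(C)=CCCc1cc(=O)cc(-c2ccccc2)o1 | intermediate
7 | 5-methyl-2-(4-oxo-6-phenyl-4H-pyran-2-yl)hex-4-enoic acid (racemic) | CC(C)=CCC(C(=O)O)c1cc(=O)cc(-c2ccccc2)o1 | intermediate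
8 | 5-methyl-2-(4-oxo-6-phenyl-4H-pyran-2-yl)hex-4-enoyl chloride (racemic) | CC(C)=CCC(C(=O)Cl)c1cc(=O)cc(-c2ccccc2)o1 | intermediate
9 | chloroacetaldehyde dimethyl acetal (2-chloro-1,1-dimethoxyethane) | COC(CCl)OC | starting material
10 | methoxyacetylene (methoxyethyne) | COC#C | intermediate
11 | 5-methyl-2-(4-oxo-6-phenyl-4H-pyran-2-yl)hexa-1,4-dien-1-one (pyranonyl prenyl ketene) | CC(C)=CCC(=C=O)c1cc(=O)cc(-c2ccccc2)o1 | intermediate
12 | 3-methoxy-4-(3-methylbut-2-en-1-yl)-4-(4-oxo-6-phenyl-4H-pyran-2-yl)cyclobut-2-en-1-one (racemic) | COC1=CC(=O)C1(CC=C(C)C)c2cc(=O)cc(-c3ccccc3)o2 | intermediate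
13 | (3E)-3-methoxy-7-methyl-4-(4-oxo-6-phenyl-4H-pyran-2-yl)octa-1,3,6-trien-1-one (pyranonyl cis to the ketenyl carbon) | O=C=C/C(OC)=C(/CC=C(C)C)c1cc(=O)cc(-c2ccccc2)o1 | intermediate
14 | 7-methoxy-8-(3-methylbut-2-en-1-yl)-2-phenyl-4aH-chromene-4,5-dione (racemic) | COC1=CC(=O)C2C(=O)C=C(c3ccccc3)OC2=C1CC=C(C)C | intermediate
15 | 5-hydroxy-7-methoxy-8-(3-methylbut-2-en-1-yl)-2-phenyl-4H-chromen-4-one | COc1cc(O)c2c(=O)cc(-c3ccccc3)oc2c1CC=C(C)C | intermediate
16 | 5,7-dimethoxy-8-(3-methylbut-2-en-1-yl)-2-phenyl-4H-chromen-4-one | COc1cc(OC)c2c(=O)cc(-c3ccccc3)oc2c1CC=C(C)C | intermediate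
17 | 8-(2,3-dihydroxy-3-methylbutyl)-5,7-dimethoxy-2-phenyl-4H-chromen-4-one (racemic) | COc1cc(OC)c2c(=O)cc(-c3ccccc3)oc2c1CC(O)C(C)(C)O | intermediate
18 | 8-(3-hydroxy-3-methyl-2-oxobutyl)-5,7-dimethoxy-2-phenyl-4H-chromen-4-one | COc1cc(OC)c2c(=O)cc(-c3ccccc3)oc2c1CC(=O)C(C)(C)O | intermediate
19 | 8-[1-(dimethylamino)-4-hydroxy-4-methyl-3-oxopent-1-en-2-yl]-5,7-dimethoxy-2-phenyl-4H-chromen-4-one (alkene geometry not defined) | COc1cc(OC)c2c(=O)cc(-c3ccccc3)oc2c1C(=CN(C)C)C(=O)C(C)(C)O | intermediate
20 | tachrosin, 4-(5,7-dimethoxy-4-oxo-2-phenyl-4H-chromen-8-yl)-2,2-dimethylfuran-3(2H)-one | COc1cc(OC)c2c(=O)cc(-c3ccccc3)oc2c1C1=COC(C)(C)C1=O | target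

**Count**

Total steps: 11. Longest linear sequence: 10 steps (steps 1 to 5 and 7 to 11); step 6 is a one-step side branch that supplies the alkyne.

**Steps most likely to fail**

1. Step 7. The ketene may be consumed by oligomerisation or by acylating the phenol already formed. The dienylketene of the wrong geometry may be trapped by intramolecular [2+2] addition to the prenyl alkene before it can revert. The volatile alkyne may be lost before the cycloaddition.
Fallback (known chemistry, ring A bought instead of built): the route is re-entered from prenyl bromide 5. Commercial tectochrysin (5-hydroxy-7-methoxyflavone) would be O-alkylated with 5 (K2CO3, DMF, 60 °C) to 7-methoxy-5-(3-methylbut-2-en-1-yloxy)-2-phenyl-4H-chromen-4-one F1. Warming F1 with catalytic Eu(fod)3, europium tris(6,6,7,7,8,8,8-heptafluoro-2,2-dimethyloctane-3,5-dionate), in CHCl3 should effect the para-Claisen–Cope sequence: the allyl unit moves from oxygen to C6 with inversion and then to C8 with a second inversion. This comes back to the route at 15.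

2. Step 4. Proton transfer from the carboxylate product to unreacted enolate may stall the carboxylation. The vinylogous β-keto acid may also decarboxylate during acidification and isolation.
Fallback (ester first, free acid never formed): it sets out from pyranone 4. Double deprotonation with LiN(SiMe3)2 (2.2 equiv) and C-acylation with diallyl carbonate would give allyl (4-oxo-6-phenyl-4H-pyran-2-yl)acetate F2. Alkylation with prenyl bromide 5 (K2CO3, acetone) would give allyl 5-methyl-2-(4-oxo-6-phenyl-4H-pyran-2-yl)hex-4-enoate F3. Deallylation with catalytic Pd(PPh3)4 and sodium 2-ethylhexanoate would deliver sodium 5-methyl-2-(4-oxo-6-phenyl-4H-pyran-2-yl)hex-4-enoate F4. Oxalyl chloride with a trace of DMF at 0 °C would convert this salt directly into acid chloride 8, where the route is rejoined.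

3. Step 11. Condensation at the methylene shielded by the two ortho substituents of ring A may be slow. The prolonged heating then needed may degrade the α-ketol by acyloin-type rearrangement.
Fallback (enolate formylation instead of amide acetal condensation): it sets out from hydroxy ketone 18. Claisen formylation with NaH (2.2 equiv) and ethyl formate in THF at 0 °C to rt would give 8-(1,4-dihydroxy-4-methyl-3-oxopent-1-en-2-yl)-5,7-dimethoxy-2-phenyl-4H-chromen-4-one F5. Cyclodehydration with catalytic p-toluenesulfonic acid in toluene would close the furanone and arrive at 20.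

**Further compounds**

F1 | step 7 | 7-methoxy-5-(3-methylbut-2-en-1-yloxy)-2-phenyl-4H-chromen-4-one | COc1cc(OCC=C(C)C)c2c(=O)cc(-c3ccccc3)oc2c1
F2 | step 4 | allyl (4-oxo-6-phenyl-4H-pyran-2-yl)acetate | C=CCOC(=O)Cc1cc(=O)cc(-c2ccccc2)o1
F3 | step 4 | allyl 5-methyl-2-(4-oxo-6-phenyl-4H-pyran-2-yl)hex-4-enoate | C=CCOC(=O)C(CC=C(C)C)c1cc(=O)cc(-c2ccccc2)o1
F4 | step 4 | sodium 5-methyl-2-(4-oxo-6-phenyl-4H-pyran-2-yl)hex-4-enoate | CC(C)=CCC(C(=O)[O-])c1cc(=O)cc(-c2ccccc2)o1.[Na+]
F5 | step 11 | 8-(1,4-dihydroxy-4-methyl-3-oxopent-1-en-2-yl)-5,7-dimethoxy-2-phenyl-4H-chromen-4-one | COc1cc(OC)c2c(=O)cc(-c3ccccc3)oc2c1C(=CO)C(=O)C(C)(C)O
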